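Ring B of the target carries C8 (CHMe), quaternary C9 (Me, CH2Ar), C10–H and quaternary C5–Me in a row. These are the four sp3 carbons of a cyclohexene, so ring B is cut across C5–C10 and C8–C9. A type-1 intramolecular Diels–Alder reaction of an acyclic, achiral trienal then closes rings A and B of the trans-decalin and sets all four centres at once, with a chiral boron Lewis acid choosing the enantiomer. The precursor is a (2E,8E,10E)-2,8-dimethyldodeca-2,8,10-trienal whose C6 carbonyl (later C3) is masked as a 1,3-dithiane. Aryl group, C3 ketone and C4 side chain follow afterwards.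

Key step: step 8

Remark on locants: C1–C10 are the decalin carbons of the target. Ring A is C1–C5 and C10 (C3 carbonyl, C4 bearing the acid chain); ring B is C5–C10 (C8–Me, C9–Me/CH2Ar).

Remark on the precursor: the C3 carbonyl is carried as a 1,3-dithiane instead of an O,O-ketal; carbon skeleton, alkene geometries, bonds formed and rings closed are unchanged. The dithiane is the acyl-anion linchpin that joins the two chains, survives release of the aldehyde from its O,O-acetal, and offers no hard donor to a boron Lewis acid.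

Remark on connectivity: the single CH2 between C3 and the diene (C4) is the CH2 of the dienyl bromide itself. A three-carbon ketone azaenolate alkylated by that bromide would insert a second CH2 and give a five-atom tether.

Assumption: the catalyst antipode in step 8 is assigned from the accepted binding model for 2-substituted enals (B–O coordination plus formyl C–H···O contact). Both antipodes are commercial, so only the catalyst label depends on this assignment.

Step 1
Reactants: 1 (E)-but-2-enal (crotonaldehyde); 2 ethyl 2-(triphenylphosphoranylidene)propanoate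
Product: 3 ethyl (2E,4E)-2-methylhexa-2,4-dienoate
Conditions: CH2Cl2, 0 °C → rt
Reagents that add atoms: none
Why: Wittig olefination with an ester-stabilised ylide gives the (2E)-trisubstituted alkene, and the (E)-propenyl unit of 1 is carried over unchanged.

Step 2
Reactants: 3 ethyl (2E,4E)-2-methylhexa-2,4-dienoate
Product: 4 (2E,4E)-2-methylhexa-2,4-dien-1-ol
Conditions: DIBAL-H (2.2 equiv), CH2Cl2, −78 → 0 °C; Rochelle salt
Reagents that add atoms: none
Why: DIBAL-H reduces the conjugated ester by 1,2-hydride delivery to the allylic alcohol and leaves the diene untouched.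

Step 3
Reactants: 4 (2E,4E)-2-methylhexa-2,4-dien-1-ol
Product: 5 (2E,4E)-1-bromo-2-methylhexa-2,4-diene
Conditions: PBr3 (0.4 equiv), Et2O, −10 °C; used crude at once
Reagents that add atoms: phosphorus tribromide, BrP(Br)Br
Why: SN2 displacement of the activated primary allylic alcohol by bromide at low temperature keeps both alkene geometries, and immediate use limits allylic transposition.

Step 4
Reactants: 6 1,3-dithiane; 7 3-bromo-1,1-dimethoxypropane
Product: 9 2-(3,3-dimethoxypropyl)-1,3-dithiane, via 2-lithio-1,3-dithiane 8 (not isolated)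
Conditions: n-BuLi, THF, −30 °C; then 7, −78 °C → rt
Reagents that add atoms: none
Why: Corey–Seebach alkylation, in which the sulfur-stabilised C2 anion displaces the primary bromide while the dimethyl acetal is inert to the base.

Step 5
Reactants: 9 2-(3,3-dimethoxypropyl)-1,3-dithiane; 5 (2E,4E)-1-bromo-2-methylhexa-2,4-diene
Product: 11 2-(3,3-dimethoxypropyl)-2-[(2E,4E)-2-methylhexa-2,4-dien-1-yl]-1,3-dithiane, via 2-lithio dithiane 10 (not isolated)
Conditions: n-BuLi, THF, −25 °C, 2 h; then 5, −78 → 0 °C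
Reagents that add atoms: none
Why: second Corey–Seebach alkylation, in which the hindered dithianyl anion attacks the unhindered primary allylic carbon of 5 (SN2), placing exactly one CH2 (C4) between masked C3 and the diene with the (E,E) geometry intact.

Step 6
Reactants: 11 2-(3,3-dimethoxypropyl)-2-[(2E,4E)-2-methylhexa-2,4-dien-1-yl]-1,3-dithiane
Product: 12 3-{2-[(2E,4E)-2-methylhexa-2,4-dien-1-yl]-1,3-dithian-2-yl}propanal
Conditions: TsOH·H2O (10 mol%), acetone/H2O 10:1, rt
Reagents that add atoms: water, O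
Why: acid-catalysed hydrolysis of the O,O-acetal; the S,S-acetal does not ionise under these conditions, and the skipped diene cannot move into conjugation because C3 is never a free carbonyl.

Step 7
Reactants: 12 3-{2-[(2E,4E)-2-methylhexa-2,4-dien-1-yl]-1,3-dithian-2-yl}propanal; 13 2-(triphenylphosphoranylidene)propanal
Product: 14 (2E)-2-methyl-5-{2-[(2E,4E)-2-methylhexa-2,4-dien-1-yl]-1,3-dithian-2-yl}pent-2-enal, i.e. the 1,3-dithiane of (2E,8E,10E)-2,8-dimethyl-6-oxododeca-2,8,10-trienal
Conditions: toluene, 80 °C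
Reagents that add atoms: none
Why: Wittig olefination with a formyl-stabilised ylide gives the (E)-2-methylenal, and the α-branched enal product reacts with the ylide far more slowly than aldehyde 12.

Step 8
Reactants: 14 (2E)-2-methyl-5-{2-[(2E,4E)-2-methylhexa-2,4-dien-1-yl]-1,3-dithian-2-yl}pent-2-enal
Product: 15 (1S,2S,4aR,8aS)-1,2,4a-trimethyl-6,6-(propane-1,3-diyldisulfanediyl)-1,2,4a,5,6,7,8,8a-octahydronaphthalene-1-carbaldehyde (trans-fused; spiro-1,3-dithiane at C6 of the naphthalene numbering)
Conditions: (R)-3,3-diphenyl-1-(o-tolyl)tetrahydro-1H,3H-pyrrolo[1,2-c][1,3,2]oxazaborole (20 mol%), Tf2NH (18 mol%), CH2Cl2, −78 → −40 °C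
Reagents that add atoms: none
Why: Boron-bound (E)-2-methylenal and tethered (E,E)-diene combine in a concerted, asynchronous [4+2] cycloaddition in which the C5–C10 bond runs ahead of the C8–C9 bond; the closest known reaction type is the chiral boron Lewis acid-catalysed intramolecular Diels–Alder reaction of 2-methyldeca-2,7,9-trienals to trans-fused bicyclic aldehydes. Ring B (C5, C6=C7, C8, C9, C10) closes as the cycloadduct ring, and ring A (C10, C1, C2, C3, C4, C5) closes as a six-membered ring through the four-carbon tether held chair-like and anti to the diene. C9 and C10 inherit the E geometry of the enal (formyl cis to H-10, C9–Me cis to C1), and C5 and C8 inherit the geometry of the diene (C5–Me inside, C4 and C8–Me outside and therefore cis). The endo position of the formyl group places it cis to C4 and C8–Me, which makes H-10 anti to C5–Me (trans-decalin) and C8–Me cis to the future benzylic carbon. The absolute configuration is set by the catalyst, which holds the formyl group by B–O coordination and a formyl C–H···O contact and covers the C9-Re face, so that the diene adds to the C9-Si/C10-Re face. The selectivities needed are endo over exo and one enal face: the chair tether with Lewis acid-enhanced secondary overlap provides the first and the catalyst the second, while the dithiane favours ring closure (gem-disubstituent effect) and cannot sequester boron.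

Step 9
Reactants: 16 4-methoxy-2-methylphenol
Product: 17 2-bromo-4-methoxy-6-methylphenol
Conditions: NBS (1.0 equiv), i-Pr2NH (10 mol%), CH2Cl2, 0 °C
Reagents that add atoms: N-bromosuccinimide, O=C1CCC(=O)N1Br
Why: electrophilic aromatic bromination ortho to the free hydroxyl group, whose para position is blocked by OMe and whose other ortho position by CH3.

Step 10
Reactants: 17 2-bromo-4-methoxy-6-methylphenol
Product: 18 1-bromo-2,5-dimethoxy-3-methylbenzene
Conditions: MeI, K2CO3, acetone, reflux
Reagents that add atoms: iodomethane, CI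
Why: Williamson O-methylation of the phenoxide.

Step 11
Reactants: 18 1-bromo-2,5-dimethoxy-3-methylbenzene; 15 (1S,2S,4aR,8aS)-1,2,4a-trimethyl-6,6-(propane-1,3-diyldisulfanediyl)-1,2,4a,5,6,7,8,8a-octahydronaphthalene-1-carbaldehyde
Product: 20 (2,5-dimethoxy-3-methylphenyl)[(1S,2S,4aR,8aS)-1,2,4a-trimethyl-6,6-(propane-1,3-diyldisulfanediyl)-1,2,4a,5,6,7,8,8a-octahydronaphthalen-1-yl]methanol (both carbinol epimers), via (2,5-dimethoxy-3-methylphenyl)lithium 19 (not isolated)
Conditions: n-BuLi, THF, −78 °C; then 15, −78 → −30 °C; H2O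
Reagents that add atoms: none
Why: bromine–lithium exchange followed by 1,2-addition of the aryllithium to the non-enolisable neopentyl aldehyde; the dithiane has no acidic proton, and the new carbinol centre is removed in step 12.

Step 12
Reactants: 20 (2,5-dimethoxy-3-methylphenyl)[(1S,2S,4aR,8aS)-1,2,4a-trimethyl-6,6-(propane-1,3-diyldisulfanediyl)-1,2,4a,5,6,7,8,8a-octahydronaphthalen-1-yl]methanol
Product: 21 1-{[(1S,2S,4aR,8aS)-1,2,4a-trimethyl-6,6-(propane-1,3-diyldisulfanediyl)-1,2,4a,5,6,7,8,8a-octahydronaphthalen-1-yl]methyl}-2,5-dimethoxy-3-methylbenzene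
Conditions: Et3SiH (3 equiv), TFA, CH2Cl2, −20 → 0 °C, short contact
Reagents that add atoms: none
Why: ionic hydrogenation, in which TFA ionises the o-methoxy-stabilised benzylic alcohol and the silane transfers hydride faster than the cation can rearrange; dithiane, disubstituted ring alkene and aryl ethers are inert at this temperature.

Step 13
Reactants: 21 1-{[(1S,2S,4aR,8aS)-1,2,4a-trimethyl-6,6-(propane-1,3-diyldisulfanediyl)-1,2,4a,5,6,7,8,8a-octahydronaphthalen-1-yl]methyl}-2,5-dimethoxy-3-methylbenzene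
Product: 22 (4aS,5S,6S,8aR)-5-[(2,5-dimethoxy-3-methylphenyl)methyl]-5,6,8a-trimethyl-3,4,4a,5,6,8a-hexahydronaphthalen-2(1H)-one
Conditions: MeI (excess), CaCO3, MeCN/H2O 4:1, 45 °C
Reagents that add atoms: water, O
Why: alkylative dethioacetalisation, in which S-methylation makes sulfur a leaving group and water delivers the carbonyl oxygen while CaCO3 buffers the HI; arene and ring alkene do not react with iodomethane.

Step 14
Reactants: 22 (4aS,5S,6S,8aR)-5-[(2,5-dimethoxy-3-methylphenyl)methyl]-5,6,8a-trimethyl-3,4,4a,5,6,8a-hexahydronaphthalen-2(1H)-one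
Product: 24 (4aS,5S,6S,8aR)-5-[(2,5-dimethoxy-3-methylphenyl)methyl]-5,6,8a-trimethyl-4a,5,6,8a-tetrahydronaphthalen-2(1H)-one (C1=C2 enone in decalin locants), via trimethylsilyl enol ether 23 (not isolated)
Conditions: LDA, TMSCl, THF, −78 °C; then Pd(OAc)2 (1.0 equiv), MeCN, rt
Reagents that add atoms: none
Why: kinetic deprotonation at the less hindered C2 methylene (C4 is neopentyl) and O-silylation, then Saegusa–Ito oxidation; only the C1=C2 enone can form because C5 carries no hydrogen, and any C3=C4 enol ether reverts to 22.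

Step 15
Reactants: 24 (4aS,5S,6S,8aR)-5-[(2,5-dimethoxy-3-methylphenyl)methyl]-5,6,8a-trimethyl-4a,5,6,8a-tetrahydronaphthalen-2(1H)-one; 25 tert-butyl prop-2-enoate (tert-butyl acrylate)
Product: 27 tert-butyl 3-[(1R,4aR,5S,6S,8aR)-5-[(2,5-dimethoxy-3-methylphenyl)methyl]-5,6,8a-trimethyl-2-oxo-1,2,4a,5,6,8a-hexahydronaphthalen-1-yl]propanoate (side chain 4β), via lithium dienolate 26 (not isolated)
Conditions: LDA (1.1 equiv), THF, −78 °C; then 25 (1.1 equiv), −78 °C; AcOH quench at −78 °C
Reagents that add atoms: none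
Why: kinetic α′-deprotonation of the enone at C4 (C2 is blocked as an sp2 carbon) gives the cross-conjugated dienolate, which undergoes Michael addition to the acrylate from the β-face, anti to the axial C5 methyl; a second, ring-forming Michael addition onto C1 is excluded by the trans ring fusion, and the 4β configuration is corrected in step 16.

Step 16
Reactants: 27 tert-butyl 3-[(1R,4aR,5S,6S,8aR)-5-[(2,5-dimethoxy-3-methylphenyl)methyl]-5,6,8a-trimethyl-2-oxo-1,2,4a,5,6,8a-hexahydronaphthalen-1-yl]propanoate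
Product: 29 tert-butyl 3-[(1S,4aR,5S,6S,8aR)-5-[(2,5-dimethoxy-3-methylphenyl)methyl]-5,6,8a-trimethyl-2-oxodecahydronaphthalen-1-yl]propanoate (side chain 4α, equatorial), via saturated 4β keto ester 28 (not isolated)
Conditions: H2 (1 atm), 5% Pt/C, EtOAc, rt; filter; then NaOMe (0.3 equiv), MeOH, rt
Reagents that add atoms: none
Why: heterogeneous hydrogenation saturates C1=C2 and C6=C7 without creating a stereocentre (platinum is chosen to suppress migration of C6=C7 towards C8); methoxide then equilibrates C4, the only epimerisable centre, through the C3 enolate towards the equatorial 4α chain, which is also the product of protonation anti to the axial C5 methyl.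

Step 17
Reactants: 29 tert-butyl 3-[(1S,4aR,5S,6S,8aR)-5-[(2,5-dimethoxy-3-methylphenyl)methyl]-5,6,8a-trimethyl-2-oxodecahydronaphthalen-1-yl]propanoate
Product: 30 3-[(1S,4aR,5S,6S,8aR)-5-[(2,5-dihydroxy-3-methylphenyl)methyl]-5,6,8a-trimethyl-2-oxodecahydronaphthalen-1-yl]propanoic acid (CNP0167047.1)
Conditions: BBr3 (6 equiv), CH2Cl2, −78 → 0 °C; H2O, work-up under argon
Reagents that add atoms: none
Why: boron tribromide cleaves both aryl methyl ethers and the tert-butyl ester (alkyl–oxygen cleavage) in one operation, and hydrolytic work-up gives the hydroquinone keto acid with C4 in its stable equatorial configuration.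

Compound list
1 | (E)-but-2-enal (crotonaldehyde) | C/C=C/C=O | starting material
2 | ethyl 2-(triphenylphosphoranylidene)propanoate | CCOC(=O)C(C)=P(c1ccccc1)(c1ccccc1)c1ccccc1 | starting material
3 | ethyl (2E,4E)-2-methylhexa-2,4-dienoate | CCOC(=O)/C(C)=C/C=C/C | intermediate
4 | (2E,4E)-2-methylhexa-2,4-dien-1-ol | OC/C(C)=C/C=C/C | intermediate
5 | (2E,4E)-1-bromo-2-methylhexa-2,4-diene | BrC/C(C)=C/C=C/C | intermediate
6 | 1,3-dithiane | C1CSCSC1 | starting material
7 | 3-bromo-1,1-dimethoxypropane | COC(CCBr)OC | starting material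
8 | 2-lithio-1,3-dithiane | [Li]C1SCCCS1 | intermediate
9 | 2-(3,3-dimethoxypropyl)-1,3-dithiane | COC(CCC1SCCCS1)OC | intermediate
10 | 2-(3,3-dimethoxypropyl)-2-lithio-1,3-dithiane | COC(CCC1([Li])SCCCS1)OC | intermediate
11 | 2-(3,3-dimethoxypropyl)-2-[(2E,4E)-2-methylhexa-2,4-dien-1-yl]-1,3-dithiane | COC(CCC1(C/C(C)=C/C=C/C)SCCCS1)OC | intermediate
12 | 3-{2-[(2E,4E)-2-methylhexa-2,4-dien-1-yl]-1,3-dithian-2-yl}propanal | O=CCCC1(C/C(C)=C/C=C/C)SCCCS1 | intermediate
13 | 2-(triphenylphosphoranylidene)propanal | O=CC(C)=P(c1ccccc1)(c1ccccc1)c1ccccc1 | starting material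
14 | (2E)-2-methyl-5-{2-[(2E,4E)-2-methylhexa-2,4-dien-1-yl]-1,3-dithian-2-yl}pent-2-enal (1,3-dithiane of (2E,8E,10E)-2,8-dimethyl-6-oxododeca-2,8,10-trienal) | O=C/C(C)=C/CCC1(SCCCS1)C/C(C)=C/C=C/C | intermediate
15 | (1S,2S,4aR,8aS)-1,2,4a-trimethyl-6,6-(propane-1,3-diyldisulfanediyl)-1,2,4a,5,6,7,8,8a-octahydronaphthalene-1-carbaldehyde | O=C[C@]1(C)[C@H]2CCC3(SCCCS3)C[C@]2(C)C=C[C@@H]1C | intermediate
16 | 4-methoxy-2-methylphenol | Cc1cc(OC)ccc1O | starting material
17 | 2-bromo-4-methoxy-6-methylphenol | Cc1cc(OC)cc(Br)c1O | intermediate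
18 | 1-bromo-2,5-dimethoxy-3-methylbenzene | Cc1cc(OC)cc(Br)c1OC | intermediate
19 | (2,5-dimethoxy-3-methylphenyl)lithium | [Li]c1cc(OC)cc(C)c1OC | intermediate
20 | (2,5-dimethoxy-3-methylphenyl)[(1S,2S,4aR,8aS)-1,2,4a-trimethyl-6,6-(propane-1,3-diyldisulfanediyl)-1,2,4a,5,6,7,8,8a-octahydronaphthalen-1-yl]methanol (carbinol epimers) | Cc1cc(OC)cc(C(O)[C@]2(C)[C@H]3CCC4(SCCCS4)C[C@]3(C)C=C[C@@H]2C)c1OC | intermediate
21 | 1-{[(1S,2S,4aR,8aS)-1,2,4a-trimethyl-6,6-(propane-1,3-diyldisulfanediyl)-1,2,4a,5,6,7,8,8a-octahydronaphthalen-1-yl]methyl}-2,5-dimethoxy-3-methylbenzene | Cc1cc(OC)cc(C[C@]2(C)[C@H]3CCC4(SCCCS4)C[C@]3(C)C=C[C@@H]2C)c1OC | intermediate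
22 | (4aS,5S,6S,8aR)-5-[(2,5-dimethoxy-3-methylphenyl)methyl]-5,6,8a-trimethyl-3,4,4a,5,6,8a-hexahydronaphthalen-2(1H)-one | Cc1cc(OC)cc(C[C@]2(C)[C@H]3CCC(=O)C[C@]3(C)C=C[C@@H]2C)c1OC | intermediate
23 | {[(4aS,5S,6S,8aR)-5-[(2,5-dimethoxy-3-methylphenyl)methyl]-5,6,8a-trimethyl-1,4,4a,5,6,8a-hexahydronaphthalen-2-yl]oxy}trimethylsilane | Cc1cc(OC)cc(C[C@]2(C)[C@H]3CC=C(O[Si](C)(C)C)C[C@]3(C)C=C[C@@H]2C)c1OC | intermediate
24 | (4aS,5S,6S,8aR)-5-[(2,5-dimethoxy-3-methylphenyl)methyl]-5,6,8a-trimethyl-4a,5,6,8a-tetrahydronaphthalen-2(1H)-one | Cc1cc(OC)cc(C[C@]2(C)[C@H]3C=CC(=O)C[C@]3(C)C=C[C@@H]2C)c1OC | intermediate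
25 | tert-butyl prop-2-enoate | C=CC(=O)OC(C)(C)C | starting material
26 | lithium dienolate of 24 (C3–OLi, C3=C4, C1=C2; configuration as in 24) | Cc1cc(OC)cc(C[C@]2(C)[C@H]3C=CC(O[Li])=C[C@]3(C)C=C[C@@H]2C)c1OC | intermediate
27 | tert-butyl 3-[(1R,4aR,5S,6S,8aR)-5-[(2,5-dimethoxy-3-methylphenyl)methyl]-5,6,8a-trimethyl-2-oxo-1,2,4a,5,6,8a-hexahydronaphthalen-1-yl]propanoate | Cc1cc(OC)cc(C[C@]2(C)[C@H]3C=CC(=O)[C@H](CCC(=O)OC(C)(C)C)[C@]3(C)C=C[C@@H]2C)c1OC | intermediate
28 | tert-butyl 3-[(1R,4aR,5S,6S,8aR)-5-[(2,5-dimethoxy-3-methylphenyl)methyl]-5,6,8a-trimethyl-2-oxodecahydronaphthalen-1-yl]propanoate | Cc1cc(OC)cc(C[C@]2(C)[C@H]3CCC(=O)[C@H](CCC(=O)OC(C)(C)C)[C@]3(C)CC[C@@H]2C)c1OC | intermediate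
29 | tert-butyl 3-[(1S,4aR,5S,6S,8aR)-5-[(2,5-dimethoxy-3-methylphenyl)methyl]-5,6,8a-trimethyl-2-oxodecahydronaphthalen-1-yl]propanoate | Cc1cc(OC)cc(C[C@]2(C)[C@H]3CCC(=O)[C@@H](CCC(=O)OC(C)(C)C)[C@]3(C)CC[C@@H]2C)c1OC | intermediate
30 | 3-[(1S,4aR,5S,6S,8aR)-5-[(2,5-dihydroxy-3-methylphenyl)methyl]-5,6,8a-trimethyl-2-oxodecahydronaphthalen-1-yl]propanoic acid | Cc1cc(O)cc(C[C@]2(C)[C@H]3CCC(=O)[C@@H](CCC(=O)O)[C@]3(C)CC[C@@H]2C)c1O | target

Total step count: 17.
Longest linear sequence: 14 steps (1–3, 5–8, 11–17, from crotonaldehyde).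

Steps most likely to fail

1. Step 8. The cycloaddition may stall at the fully substituted diene terminus C5 and give way to cationic side reactions of the diene. It may also lose its endo preference or discriminate poorly between the two enal faces. The fallback replaces catalyst control by a covalent auxiliary on a more electrophilic dienophile. It sets out from 14, which is acetalised with the bis-trimethylsilyl ether of anti-pentane-2,4-diol (one enantiomer, chosen for the required dienophile face) and catalytic TMSOTf at −78 °C to give trans-4,6-dimethyl-2-[(2E,8E,10E)-trienyl]-1,3-dioxane F1. Catalytic TfOH in CH2Cl2 at −78 °C opens F1 to the vinyl-oxocarbenium ion, which undergoes the ionic intramolecular Diels–Alder reaction and recloses to the cycloadduct acetal F2. The diastereomers of F2 are separated by chromatography, and the one with the (1S,2S,4aR,8aS) core is hydrolysed (aqueous oxalic acid, THF) to come back to the route at 15.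

2. Step 15. Anionic oligomerisation of the acrylate and proton exchange between the ester enolate and the product may leave little mono-adduct at the hindered C4 position. The fallback uses an acceptor whose adduct is a stabilised, non-propagating carbanion, followed by a separate desilylation. It sets out from 24, whose lithium dienolate 26 is added to tert-butyl 2-(trimethylsilyl)acrylate at −78 °C to give the α-silyl ester F3. Protodesilylation of F3 (TBAF, wet THF, 0 °C) comes back to the route at 27.

3. Step 16. The base equilibration at C4 may stop at an unfavourable mixture of epimers, because the equatorial chain is opposed by gauche contacts with both C5 substituents. The fallback sets C4 by kinetic protonation instead of equilibration. It sets out from 24: LDA and dimethylmethyleneiminium iodide give the Mannich base F4, and quaternisation (MeI) with elimination (NaHCO3) gives the 4-methylene dienone F5. Mukaiyama–Michael addition of 1-tert-butoxy-1-(tert-butyldimethylsilyloxy)ethene to the exocyclic CH2 of F5 (catalytic TBSOTf, CH2Cl2, −78 °C) gives the silyl dienol ether F6. Protodesilylation at −78 °C (TBAF/AcOH) protonates C4 from the β-face, anti to the C5 methyl, and gives the 4α ester F7, the C4 epimer of 27. Hydrogenation of F7 (H2, Pt/C, EtOAc, no base) comes back to the route at 29.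

Further compounds
F1 | step 8 | trans-4,6-dimethyl-2-[(1E)-1-methyl-4-{2-[(2E,4E)-2-methylhexa-2,4-dien-1-yl]-1,3-dithian-2-yl}but-1-en-1-yl]-1,3-dioxane (configuration of the diol auxiliary not encoded in the SMILES of F1 and F2) | C/C=C/C=C(C)/CC1(SCCCS1)CC/C=C(C)/C1OC(C)CC(C)O1
F2 | step 8 | trans-4,6-dimethyl-2-[(1S,2S,4aR,8aS)-1,2,4a-trimethyl-6,6-(propane-1,3-diyldisulfanediyl)-1,2,4a,5,6,7,8,8a-octahydronaphthalen-1-yl]-1,3-dioxane | C1(OC(C)CC(C)O1)[C@]2(C)[C@H]3CCC4(SCCCS4)C[C@]3(C)C=C[C@@H]2C
F3 | step 15 | tert-butyl 3-[(1R,4aR,5S,6S,8aR)-5-[(2,5-dimethoxy-3-methylphenyl)methyl]-5,6,8a-trimethyl-2-oxo-1,2,4a,5,6,8a-hexahydronaphthalen-1-yl]-2-(trimethylsilyl)propanoate | Cc1cc(OC)cc(C[C@]2(C)[C@H]3C=CC(=O)[C@H](CC(C(=O)OC(C)(C)C)[Si](C)(C)C)[C@]3(C)C=C[C@@H]2C)c1OC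
F4 | step 16 | 4β-(dimethylaminomethyl) derivative of 24 (decalin locants) | Cc1cc(OC)cc(C[C@]2(C)[C@H]3C=CC(=O)[C@H](CN(C)C)[C@]3(C)C=C[C@@H]2C)c1OC
F5 | step 16 | 4-methylene derivative of 24 (decalin locants) | Cc1cc(OC)cc(C[C@]2(C)[C@H]3C=CC(=O)C(=C)[C@]3(C)C=C[C@@H]2C)c1OC
F6 | step 16 | tert-butyl 3-[3-(tert-butyldimethylsilyloxy)-dienyl]propanoate: C3 silyl dienol ether (C1=C2, C3=C4) carrying the C4 propanoate chain | Cc1cc(OC)cc(C[C@]2(C)[C@H]3C=CC(O[Si](C)(C)C(C)(C)C)=C(CCC(=O)OC(C)(C)C)[C@]3(C)C=C[C@@H]2C)c1OC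
F7 | step 16 | tert-butyl 3-[(1S,4aR,5S,6S,8aR)-5-[(2,5-dimethoxy-3-methylphenyl)methyl]-5,6,8a-trimethyl-2-oxo-1,2,4a,5,6,8a-hexahydronaphthalen-1-yl]propanoate | Cc1cc(OC)cc(C[C@]2(C)[C@H]3C=CC(=O)[C@@H](CCC(=O)OC(C)(C)C)[C@]3(C)C=C[C@@H]2C)c1OC
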